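Prenyl stands for 3-methylbut-2-en-1-yl throughout; ring and atom labels follow isoflavanone numbering (ring A C4a–C8a, ring C O1–C4, ring B primed).

## The problem

The target 27 is a 3-hydroxyisoflavanone: a chroman-4-one (ring C) fused to a phloroglucinol-type ring A with free hydroxyls at C5 and C7, bearing at C3 a hydroxyl and ring B, a 2',4'-dimethoxy-3'-prenylphenyl group. C3 is the only stereocentre, a fully substituted benzylic carbinol between the C4 ketone and the C2 methylene, and it must be R. With no second stereocentre nothing can be relayed, so the configuration has to come from a reagent or catalyst, best at a stage where the two one-carbon arms on C3 (future C2 and C4) are still alike. Once set, C3 cannot epimerise through an enol. The tertiary alcohol, activated by the ortho and para methoxy groups of ring B, can however ionise in strong acid and lose water towards the isoflavone, and open-chain precursors with a hydroxymethyl group on C3 can lose formaldehyde by retro-aldol cleavage in strong base. The prenyl olefin forbids hydrogenolysis, electrophilic oxidants and hot mineral acid, which excludes benzyl ethers; ring A cannot be carried as methyl ethers because the two methyl ethers of ring B must stay. The free ring A is a strong carbon nucleophile at C6 and C8 and is best unmasked late. The enabling feature is that C4a and C8a are adjacent ring A carbons bearing the C4 acyl carbon and O1, with the C5 oxygen next to C4a: this is the pattern left when a 3,5-dioxygenated aryne inserts into the C(=O)–O bond of a carboxylic acid, the alkoxy group beside the aryne sending oxygen to C8a and the acyl group to C4a.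

## Retrosynthesis

**27 to 26 (cut O1–C2).** C2 is a primary carbon, so its ether bond to the ring A oxygen can be made by dehydrative alkylation without touching C3. Cutting C3–C4 or O1–C8a instead would need an acyl anion addition to a hindered ketone or a substitution on an electron-rich arene. The precursor is the open-chain pentaol 26, in which the two ortho hydroxyls of the trihydroxyphenyl ketone are equivalent, so no regiochemical question arises. The forward reaction must be neutral, because 27 can dehydrate to the isoflavone, and must prefer the phenol over the tertiary alcohol as nucleophile.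

**26 to 25 (protecting groups).** The diol is masked as an acetonide and the C5 and C7 oxygens as methoxymethyl ethers, giving ketone 25. All three groups resist fluoride, organolithiums and mild base, and all fall in one mild acid treatment that spares the prenyl group. The alternative of keeping the methoxymethyl ethers through ring closure would end the route with an acid step on the dehydration-prone target.

**25 to 13 and 22 (cut C4–C4a and O1–C8a).** Both bonds joining the side chain to ring A are cut together, which gives the α-aryl glyceric acid acetonide 13 and the silyl triflate 22, the precursor of a 3,5-bis(methoxymethoxy)aryne. A Friedel–Crafts or Fries acylation of a phloroglucinol ether would form only the C–C bond, would need Lewis acids that the acetonide and ring B cannot stand, and would struggle with the fully substituted acyl carbon. The aryne insertion is run with fluoride in an aprotic solvent and delivers the free ortho phenol needed later. The cut is convergent and halves the molecule. The forward reaction must add oxygen at C8a and carbon at C4a, and must transfer the acyl group faster than the aryl anion is protonated.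

**13 back to 9 (the stereocentre).** Acid 13 comes by oxidation of alcohol 12, which comes from the benzoate 11 and the monobenzoate 10. In 10 the carbinol carbon holds two hydroxymethyl arms that differ only in one acyl group. Removing that group reveals triol 9, which is achiral with enantiotopic arms. The stereochemical problem thus reduces to a desymmetrising acylation, a catalytic reaction with both ligand antipodes available. The usual route to an α-aryl glycerate, dihydroxylation of an aryl acrylate, is not open because the prenyl olefin would react first.

**9 to 5 and 6; 5 to 4; 4 to 1 and 2 (cut C3–C1').** The triol is the adduct of an aryllithium from bromide 5 and 2,2-dimethyl-1,3-dioxan-5-one 6 after loss of acetone. Bromide 5 follows from 1,3-dimethoxy-2-prenylbenzene 4, whose only activated ring positions are equivalent. Arene 4 comes from 1,3-dimethoxybenzene 1 and prenyl bromide 2 by lithiation between the two methoxy groups. Ring B with all four substituents is thus fixed in two steps from a commodity arene.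

**22 to 20, 16, 15 and 14.** The triflate and the silyl group are ortho, so 22 is traced to the ortho-silyl carbamate 20, made by carbamate-directed lithiation of 16. Carbamate 16 comes from 3,5-bis(methoxymethoxy)phenol 15 and this from phloroglucinol 14. The carbamate serves first as directing group and then as a masked phenol.

## Roads not taken

Alternative 1: Ring B is cut across C1'–C2' and C5'–C6' into the oxygenated diene A1 and the terminal ynone A2, in which ring A already holds the C2–O1 ether and, as an aldehyde, the future C4. The Diels–Alder adduct would lose methanol and give the 2'-hydroxyaryl ketone A3. Methylation to A4 and a carbene-catalysed intramolecular crossed benzoin reaction would then form C3–C4, close ring C and set C3 in one catalytic asymmetric step.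
- Merits: the prenyl group is placed by the diene and never meets an electrophile; C3 is created by catalysis in the ring-forming step with no enantiotopic-arm differentiation and little protecting-group traffic. In stereochemical economy this road is better than the chosen one.
- Weak points: A1 is a tetrasubstituted ketene acetal that takes several steps to make and is labile. A2, A3 and A4 are aryloxymethyl ketones with an ortho aldehyde, which under base tend to intramolecular aldol condensation to a 2-aroylbenzofuran; this threatens both the methylation of the chelated 2'-hydroxyl and the basic carbene step. The aldehyde of A2 can act as a hetero-dienophile. A benzoin addition to a ketone with a 2,6-disubstituted electron-rich aryl group, from a doubly ortho-substituted electron-rich aldehyde, lies at the edge of known scope, so rate and enantioselectivity are uncertain.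
- Comparison: the chosen plan sets against the better stereochemical economy a stereocentre fixed early by a reaction of a known substrate class and untouchable afterwards, and a ring B bought in two steps instead of built.

Alternative 2: The C3–O bond is made on the intact skeleton. The prenylated isoflavone A5 would be epoxidised at C2=C3 by a hydroperoxide under chiral quaternary ammonium phase-transfer catalysis to the epoxide A6, and the C2–O bond of the oxirane would then be cleaved reductively.
- Merits: this is the shortest road, since isoflavones of this kind are reached in a few steps and the stereocentre and the C3 oxygen arrive together. A nucleophilic oxidant leaves the prenyl olefin alone. In step economy it is clearly superior.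
- Weak points: the C2=C3 bond of an isoflavone is a vinylogous ester and a poor acceptor, and peroxide or hydroxide attack at C2 tends to open the pyranone. Facial selectivity with an ortho-substituted 3-aryl group has no close model. A6 is an epoxy acetal that rearranges readily. Its reduction at C2 must spare the C4 ketone, while Lewis acids strong enough to ionise C2 also endanger the methoxymethyl ethers and the benzylic C3–O bond.
- Comparison: two consecutive steps without close precedent carry the whole route. The chosen plan is longer, but every step has a model in kind and the stereocentre never passes through a labile intermediate.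

Alternative 3: Ring A is cut at C4a–C5 and built from acetate units. The triketo ester A7, made by acylating a dioxohexanoate polyanion with an activated form of acid 13, would cyclise with Mg(OMe)2 by Claisen condensation to the trihydroxyphenyl ketone A8.
- Merits: it shares acid 13 with the chosen plan, replaces the four-step aryne precursor, needs no protecting groups on ring A and has no statistical step. On paper it is a few steps shorter.
- Weak points: acylation of a polyanion by an acyl donor with a fully substituted α-carbon is the least precedented operation. A7 can also cyclise by aldol addition to a resorcylate or dehydrate to a pyranone. The free phloroglucinol ring then travels through the acetonide cleavage unprotected.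
- Comparison: the chosen plan pays with a statistical protection of phloroglucinol 14 and a longer branch. In return both ring A bonds form regiospecifically in one step under near-neutral fluoride conditions, with precedent on alkoxy-substituted arynes.

Key step: step 12

Assumption: the (R,R)-bisoxazoline in step 4 is taken to benzoylate the arm that gives (R)-10; if the first run shows the opposite sense, the (S,S) ligand is used and nothing else changes.

## Route

Step 1
Reactants: 1 1,3-dimethoxybenzene; 2 prenyl bromide (1-bromo-3-methylbut-2-ene)
Product: 4 1,3-dimethoxy-2-prenylbenzene, via 2,6-dimethoxyphenyllithium 3 (not isolated)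
Conditions: n-BuLi, THF, 0 °C to rt; then 2, 0 °C to rt
Reagents that add atoms: none
Why: Directed ortho-lithiation between the two methoxy groups followed by SN2 alkylation of the aryllithium at the primary carbon of the allylic bromide; this places the prenyl group regiospecifically.

Step 2
Reactants: 4 1,3-dimethoxy-2-prenylbenzene
Product: 5 1-bromo-2,4-dimethoxy-3-prenylbenzene
Conditions: NBS (1.0 equiv), MeCN, −20 to 0 °C, dark
Reagents that add atoms: N-bromosuccinimide, O=C1CCC(=O)N1Br
Why: Electrophilic aromatic bromination; the two equivalent positions ortho to one and para to the other methoxy group are the only activated sites. In dry polar solvent the resorcinol diether ring should react much faster than the trisubstituted olefin.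

Step 3
Reactants: 5 1-bromo-2,4-dimethoxy-3-prenylbenzene; 6 2,2-dimethyl-1,3-dioxan-5-one
Product: 9 2-(2,4-dimethoxy-3-prenylphenyl)propane-1,2,3-triol, via (2,4-dimethoxy-3-prenylphenyl)lithium 7 (not isolated), via 5-(2,4-dimethoxy-3-prenylphenyl)-2,2-dimethyl-1,3-dioxan-5-ol 8 (not isolated)
Conditions: n-BuLi, THF, −78 °C; 6, −78 to 0 °C; then 1 M aq. HCl, rt
Reagents that add atoms: none
Why: Bromine–lithium exchange and 1,2-addition of the aryllithium to the ketone, then acid hydrolysis of the labile six-membered acetonide in the work-up. The two β-oxygens retard ionisation of the new benzylic carbinol, which remains achiral with enantiotopic arms.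

Step 4
Reactants: 9 2-(2,4-dimethoxy-3-prenylphenyl)propane-1,2,3-triol
Product: 10 (2R)-2-(2,4-dimethoxy-3-prenylphenyl)-2,3-dihydroxypropyl benzoate
Conditions: CuCl2 (5 mol%), (R,R)-Ph-BOX (5 mol%), BzCl (1.1 equiv), Et3N, THF, 0 °C to rt
Reagents that add atoms: benzoyl chloride, O=C(Cl)c1ccccc1
Why: Catalytic enantioselective desymmetrising monobenzoylation of a 2-substituted glycerol. The chiral divalent copper bisoxazoline complex chelates the tertiary hydroxyl together with one of the two enantiotopic hydroxymethyl arms and only that arm is acylated, which turns the carbinol carbon into the future C3 stereocentre.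

Step 5
Reactants: 10 (2R)-2-(2,4-dimethoxy-3-prenylphenyl)-2,3-dihydroxypropyl benzoate
Product: 11 [(4R)-4-(2,4-dimethoxy-3-prenylphenyl)-2,2-dimethyl-1,3-dioxolan-4-yl]methyl benzoate
Conditions: Me2C(OMe)2, PPTS (cat.), CH2Cl2, rt
Reagents that add atoms: 2,2-dimethoxypropane, COC(C)(C)OC
Why: Acid-catalysed transacetalisation ties the tertiary and the free primary hydroxyl into a dioxolane. It is run directly after step 4 under mild acid so that the benzoate has no occasion to migrate between the arms.

Step 6
Reactants: 11 [(4R)-4-(2,4-dimethoxy-3-prenylphenyl)-2,2-dimethyl-1,3-dioxolan-4-yl]methyl benzoate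
Product: 12 [(4S)-4-(2,4-dimethoxy-3-prenylphenyl)-2,2-dimethyl-1,3-dioxolan-4-yl]methanol
Conditions: K2CO3, MeOH, rt
Reagents that add atoms: none
Why: Base-catalysed transesterification (methanolysis) of the benzoate; the acetonide is inert to base and the descriptor changes from R to S only through the priority rules.

Step 7
Reactants: 12 [(4S)-4-(2,4-dimethoxy-3-prenylphenyl)-2,2-dimethyl-1,3-dioxolan-4-yl]methanol
Product: 13 (4R)-4-(2,4-dimethoxy-3-prenylphenyl)-2,2-dimethyl-1,3-dioxolane-4-carboxylic acid
Conditions: TEMPO (cat.), PhI(OAc)2, MeCN/H2O (1:1), rt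
Reagents that add atoms: water, O
Why: Nitroxyl-catalysed oxidation of a primary alcohol through the aldehyde hydrate to the acid; the conditions tolerate olefins and acetonides. The α-carbon has no hydrogen, so the stereocentre cannot be lost.

Step 8
Reactants: 14 phloroglucinol
Product: 15 3,5-bis(methoxymethoxy)phenol
Conditions: MOMCl (2.0 equiv), i-Pr2NEt, DMF, 0 °C to rt
Reagents that add atoms: chloromethyl methyl ether, COCCl
Why: O-Alkylation of the phenol with an α-chloro ether. The reaction is statistical on a cheap symmetric triol, and the mono- and tris-ethers are separated and recycled.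

Step 9
Reactants: 15 3,5-bis(methoxymethoxy)phenol
Product: 16 3,5-bis(methoxymethoxy)phenyl N-isopropylcarbamate
Conditions: i-PrNCO, Et3N (cat.), CH2Cl2, rt
Reagents that add atoms: isopropyl isocyanate, CC(C)N=C=O
Why: Base-catalysed addition of the phenol to an isocyanate gives the carbamate that serves as directing group and later as masked phenol.

Step 10
Reactants: 16 3,5-bis(methoxymethoxy)phenyl N-isopropylcarbamate
Product: 20 3,5-bis(methoxymethoxy)-2-(trimethylsilyl)phenyl N-isopropylcarbamate, via N-TBS carbamate 17 (not isolated), via ortho-lithiated N-TBS carbamate 18 (not isolated), via N-TBS 2-TMS carbamate 19 (not isolated)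
Conditions: TBSOTf, TMEDA, Et2O, 0 °C to rt; n-BuLi, TMEDA, −78 °C; TMSCl, −78 °C to rt; cold aq. NaHSO4 (brief)
Reagents that add atoms: chlorotrimethylsilane, C[Si](C)(C)Cl
Why: Directed ortho-metalation with in situ N-silylation of the N–H carbamate. The carbamate is the strongest directing group and acts together with the neighbouring methoxymethyl ether, so lithiation is expected at C2 between them; silyl quench and hydrolysis of the N–Si bond follow.

Step 11
Reactants: 20 3,5-bis(methoxymethoxy)-2-(trimethylsilyl)phenyl N-isopropylcarbamate
Product: 22 3,5-bis(methoxymethoxy)-2-(trimethylsilyl)phenyl trifluoromethanesulfonate, via 3,5-bis(methoxymethoxy)-2-(trimethylsilyl)phenol 21 (not isolated)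
Conditions: DBU, Et2NH, MeCN, 40 °C; then PhNTf2, rt
Reagents that add atoms: N-phenylbis(trifluoromethanesulfonimide), O=S(=O)(N(c1ccccc1)S(=O)(=O)C(F)(F)F)C(F)(F)F
Why: E1cB cleavage of the N-monoalkyl carbamate (the isocyanate is trapped by diethylamine as a urea), then O-triflation of the phenoxide in the same flask; mild base leaves the aryl–silicon bond and the acetal ethers intact.

Step 12
Reactants: 13 (4R)-4-(2,4-dimethoxy-3-prenylphenyl)-2,2-dimethyl-1,3-dioxolane-4-carboxylic acid; 22 3,5-bis(methoxymethoxy)-2-(trimethylsilyl)phenyl trifluoromethanesulfonate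
Product: 25 [(4R)-4-(2,4-dimethoxy-3-prenylphenyl)-2,2-dimethyl-1,3-dioxolan-4-yl][2-hydroxy-4,6-bis(methoxymethoxy)phenyl]methanone, via 3,5-bis(methoxymethoxy)benzyne 23 (not isolated), via ortho-cesiated aryl ester 24 (not isolated)
Conditions: CsF (4 equiv), 22 (1.5 equiv), THF, 125 °C, sealed tube
Reagents that add atoms: none
Why: Fluoride attacks silicon in 22 and triflate leaves, giving aryne 23 whose triple bond spans the future C4a and C8a. The cesium carboxylate of 13 adds through oxygen to the aryne carbon remote from the adjacent methoxymethoxy group (future C8a), because that group distorts the aryne and stabilises inductively the negative charge developing at the neighbouring carbon (future C4a). The aryl anion 24 then attacks its own ester carbonyl through a four-membered transition state, an anionic Fries-type 1,3 oxygen-to-carbon acyl shift, which forms C4–C4a and releases the phenoxide of 25. The closest known reaction type is the fluoride-induced insertion of arynes into the C–O bond of carboxylic acids to give ortho-hydroxyaryl ketones, for which alkoxy-substituted arynes show the same regiochemistry. No ring closes and no stereocentre is formed; the existing centre has no α-hydrogen and cannot epimerise in the basic medium. The step needs regioselectivity, secured by the alkoxy group beside the aryne; acyl transfer in preference to protonation of 24, favoured by the aprotic solvent and heat; and chemoselectivity for the carboxylate over the prenyl olefin and the product phenoxide, the carboxylate being the strongest nucleophile present and the phenoxide of 25 being chelated and hindered by the new ketone.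

Step 13
Reactants: 25 [(4R)-4-(2,4-dimethoxy-3-prenylphenyl)-2,2-dimethyl-1,3-dioxolan-4-yl][2-hydroxy-4,6-bis(methoxymethoxy)phenyl]methanone
Product: 26 (2R)-2-(2,4-dimethoxy-3-prenylphenyl)-2,3-dihydroxy-1-(2,4,6-trihydroxyphenyl)propan-1-one
Conditions: HCl (1.25 M in MeOH), 0 °C to 35 °C
Reagents that add atoms: none
Why: Acid-catalysed transacetalisation removes the acetonide and both methoxymethyl ethers at once. Methanol carries the formaldehyde away as its dimethyl acetal so that it cannot alkylate the free ring A, and the carbonyl group next to the benzylic carbinol disfavours its ionisation.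

Step 14
Reactants: 26 (2R)-2-(2,4-dimethoxy-3-prenylphenyl)-2,3-dihydroxy-1-(2,4,6-trihydroxyphenyl)propan-1-one
Product: 27 (3R)-3-(2,4-dimethoxy-3-prenylphenyl)-3,5,7-trihydroxy-2,3-dihydro-4H-chromen-4-one
Conditions: PPh3, DIAD (premixed, 0 °C), THF (0.01 M); then 26, 0 °C to rt
Reagents that add atoms: none
Why: Mitsunobu etherification: only the primary alcohol is activated and an ortho phenoxide closes ring C by 6-exo-tet displacement at C2; the two ortho hydroxyls are equivalent, so either gives 27. The tertiary alcohol is not acidic enough to compete and C3 is not a reacting centre; premixing the reagents keeps free azodicarboxylate away from the electron-rich ring A.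

## Compound list

1 | 1,3-dimethoxybenzene | COc1cccc(OC)c1 | starting material
2 | prenyl bromide (1-bromo-3-methylbut-2-ene) | CC(C)=CCBr | starting material
3 | 2,6-dimethoxyphenyllithium | [Li]c1c(OC)cccc1OC | intermediate (not isolated)
4 | 1,3-dimethoxy-2-prenylbenzene | COc1cccc(OC)c1CC=C(C)C | intermediate
5 | 1-bromo-2,4-dimethoxy-3-prenylbenzene | COc1ccc(Br)c(OC)c1CC=C(C)C | intermediate
6 | 2,2-dimethyl-1,3-dioxan-5-one | CC1(C)OCC(=O)CO1 | starting material
7 | (2,4-dimethoxy-3-prenylphenyl)lithium | [Li]c1ccc(OC)c(CC=C(C)C)c1OC | intermediate (not isolated)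
8 | 5-(2,4-dimethoxy-3-prenylphenyl)-2,2-dimethyl-1,3-dioxan-5-ol | COc1ccc(C2(O)COC(C)(C)OC2)c(OC)c1CC=C(C)C | intermediate (not isolated)
9 | 2-(2,4-dimethoxy-3-prenylphenyl)propane-1,2,3-triol | COc1ccc(C(O)(CO)CO)c(OC)c1CC=C(C)C | intermediate
10 | (2R)-2-(2,4-dimethoxy-3-prenylphenyl)-2,3-dihydroxypropyl benzoate | O=C(OC[C@@](O)(c1ccc(OC)c(CC=C(C)C)c1OC)CO)c1ccccc1 | intermediate
11 | [(4R)-4-(2,4-dimethoxy-3-prenylphenyl)-2,2-dimethyl-1,3-dioxolan-4-yl]methyl benzoate | O=C(OC[C@@]1(c2ccc(OC)c(CC=C(C)C)c2OC)COC(C)(C)O1)c1ccccc1 | intermediate
12 | [(4S)-4-(2,4-dimethoxy-3-prenylphenyl)-2,2-dimethyl-1,3-dioxolan-4-yl]methanol | OC[C@@]1(c2ccc(OC)c(CC=C(C)C)c2OC)COC(C)(C)O1 | intermediate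
13 | (4R)-4-(2,4-dimethoxy-3-prenylphenyl)-2,2-dimethyl-1,3-dioxolane-4-carboxylic acid | OC(=O)[C@@]1(c2ccc(OC)c(CC=C(C)C)c2OC)COC(C)(C)O1 | intermediate
14 | phloroglucinol | Oc1cc(O)cc(O)c1 | starting material
15 | 3,5-bis(methoxymethoxy)phenol | COCOc1cc(O)cc(OCOC)c1 | intermediate
16 | 3,5-bis(methoxymethoxy)phenyl N-isopropylcarbamate | CC(C)NC(=O)Oc1cc(OCOC)cc(OCOC)c1 | intermediate
17 | 3,5-bis(methoxymethoxy)phenyl N-(tert-butyldimethylsilyl)-N-isopropylcarbamate | CC(C)N(C(=O)Oc1cc(OCOC)cc(OCOC)c1)[Si](C)(C)C(C)(C)C | intermediate (not isolated)
18 | 2-lithio-3,5-bis(methoxymethoxy)phenyl N-(tert-butyldimethylsilyl)-N-isopropylcarbamate | CC(C)N(C(=O)Oc1cc(OCOC)cc(OCOC)c1[Li])[Si](C)(C)C(C)(C)C | intermediate (not isolated)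
19 | 3,5-bis(methoxymethoxy)-2-(trimethylsilyl)phenyl N-(tert-butyldimethylsilyl)-N-isopropylcarbamate | CC(C)N(C(=O)Oc1cc(OCOC)cc(OCOC)c1[Si](C)(C)C)[Si](C)(C)C(C)(C)C | intermediate (not isolated)
20 | 3,5-bis(methoxymethoxy)-2-(trimethylsilyl)phenyl N-isopropylcarbamate | CC(C)NC(=O)Oc1cc(OCOC)cc(OCOC)c1[Si](C)(C)C | intermediate
21 | 3,5-bis(methoxymethoxy)-2-(trimethylsilyl)phenol | COCOc1cc(O)c([Si](C)(C)C)c(OCOC)c1 | intermediate (not isolated)
22 | 3,5-bis(methoxymethoxy)-2-(trimethylsilyl)phenyl trifluoromethanesulfonate | COCOc1cc(OCOC)c([Si](C)(C)C)c(OS(=O)(=O)C(F)(F)F)c1 | intermediate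
23 | 3,5-bis(methoxymethoxy)benzyne | COCOC1=CC(OCOC)=CC#C1 | intermediate (not isolated)
24 | 2-cesio-3,5-bis(methoxymethoxy)phenyl (4R)-4-(2,4-dimethoxy-3-prenylphenyl)-2,2-dimethyl-1,3-dioxolane-4-carboxylate | COCOc1cc(OCOC)c([Cs])c(OC(=O)[C@@]2(c3ccc(OC)c(CC=C(C)C)c3OC)COC(C)(C)O2)c1 | intermediate (not isolated)
25 | [(4R)-4-(2,4-dimethoxy-3-prenylphenyl)-2,2-dimethyl-1,3-dioxolan-4-yl][2-hydroxy-4,6-bis(methoxymethoxy)phenyl]methanone | COCOc1cc(O)c(C(=O)[C@@]2(c3ccc(OC)c(CC=C(C)C)c3OC)COC(C)(C)O2)c(OCOC)c1 | intermediate
26 | (2R)-2-(2,4-dimethoxy-3-prenylphenyl)-2,3-dihydroxy-1-(2,4,6-trihydroxyphenyl)propan-1-one | COc1ccc([C@@](O)(CO)C(=O)c2c(O)cc(O)cc2O)c(OC)c1CC=C(C)C | intermediate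
27 | (3R)-3-(2,4-dimethoxy-3-prenylphenyl)-3,5,7-trihydroxy-2,3-dihydro-4H-chromen-4-one | COc1ccc([C@@]2(O)COc3cc(O)cc(O)c3C2=O)c(OC)c1CC=C(C)C | target

## Step count and risks

Total: 14 steps. Longest linear sequence: 10 steps (steps 1–7 and 12–14, from 1); the aryne branch from 14 adds steps 8–11.

**Step 12 (key step).** Protonation of the aryl anion may outrun the acyl shift, because the ester carbonyl sits next to a fully substituted carbon; the aryne may also be consumed by an ene reaction with the prenyl group or by arylation of the product phenoxide. Fallback, from 12 and 14, rejoining at 26: alcohol 12 is oxidised with Dess–Martin periodinane to (4R)-4-(2,4-dimethoxy-3-prenylphenyl)-2,2-dimethyl-1,3-dioxolane-4-carbaldehyde F1. Phloroglucinol 14 is exhaustively protected to 1,3,5-tris(methoxymethoxy)benzene F2, which is lithiated between two ether oxygens with n-BuLi and added to F1. This gives [(4R)-4-(2,4-dimethoxy-3-prenylphenyl)-2,2-dimethyl-1,3-dioxolan-4-yl][2,4,6-tris(methoxymethoxy)phenyl]methanol F3, whose carbinol epimers are of no consequence. Oxidation with Dess–Martin periodinane gives [(4R)-4-(2,4-dimethoxy-3-prenylphenyl)-2,2-dimethyl-1,3-dioxolan-4-yl][2,4,6-tris(methoxymethoxy)phenyl]methanone F4, and methanolic HCl as in step 13 gives 26.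

**Step 4.** Discrimination between the enantiotopic arms may be poor, because the ortho methoxy group of ring B can compete with the diol for copper and loosen the chelate that carries the chiral information; benzoyl migration between the arms would erode the enantiomeric purity further. Fallback, from 9, rejoining at 12: the stereocentre is set by an enzyme instead. Triol 9 is acetylated with vinyl acetate under a lipase (Burkholderia cepacia lipase in t-BuOMe, chosen by screening for the enzyme that acylates the required arm) to (2R)-2-(2,4-dimethoxy-3-prenylphenyl)-2,3-dihydroxypropyl acetate F5. Acetonide formation as in step 5 gives [(4R)-4-(2,4-dimethoxy-3-prenylphenyl)-2,2-dimethyl-1,3-dioxolan-4-yl]methyl acetate F6, and methanolysis with K2CO3 gives 12.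

**Step 10.** Lithiation may compete at C4 between the two methoxymethyl ethers, and the lithiated carbamate may undergo an anionic carbamoyl shift if it warms before the silyl quench. Fallback, from 15, rejoining at 21 and hence 22: regiochemistry is set by electrophilic substitution instead of deprotonation. Phenol 15 is brominated ortho to the hydroxyl (NBS, i-Pr2NH cat., CH2Cl2, −78 °C) to 2-bromo-3,5-bis(methoxymethoxy)phenol F7 and O-silylated with hexamethyldisilazane to [2-bromo-3,5-bis(methoxymethoxy)phenoxy]trimethylsilane F8. n-BuLi then triggers bromine–lithium exchange and a retro-Brook 1,3 oxygen-to-carbon silyl shift, giving the lithium salt of 21, which is triflated in the same flask with PhNTf2 to 22.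

**Step 14.** Intermolecular etherification through the more acidic para hydroxyl, amination of ring A by the azodicarboxylate, or closure of the diol to an oxirane may compete with ring closure when three phenols are free. Fallback, from 25, rejoining at 27: the ring is closed before ring A is unmasked. Selective hydrolysis of the acetonide (80% aq. AcOH, 40 °C) gives (2R)-2-(2,4-dimethoxy-3-prenylphenyl)-2,3-dihydroxy-1-[2-hydroxy-4,6-bis(methoxymethoxy)phenyl]propan-1-one F9, which has a single acidic hydroxyl. Mitsunobu closure gives (3R)-3-(2,4-dimethoxy-3-prenylphenyl)-3-hydroxy-5,7-bis(methoxymethoxy)-2,3-dihydro-4H-chromen-4-one F10, and short, cold methanolic HCl releases 27.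

**Step 2.** Bromine may add to the prenyl double bond or substitute its allylic positions. Fallback, from 1, rejoining at 5: the order is reversed. Arene 1 is brominated with NBS in MeCN to 1-bromo-2,4-dimethoxybenzene F11, which is deprotonated between the methoxy groups with lithium diisopropylamide at −78 °C and alkylated with prenyl bromide 2 to give 5.

## Further compounds

F1 | step 12 | (4R)-4-(2,4-dimethoxy-3-prenylphenyl)-2,2-dimethyl-1,3-dioxolane-4-carbaldehyde | O=C[C@@]1(c2ccc(OC)c(CC=C(C)C)c2OC)COC(C)(C)O1
F2 | step 12 | 1,3,5-tris(methoxymethoxy)benzene | COCOc1cc(OCOC)cc(OCOC)c1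
F3 | step 12 | [(4R)-4-(2,4-dimethoxy-3-prenylphenyl)-2,2-dimethyl-1,3-dioxolan-4-yl][2,4,6-tris(methoxymethoxy)phenyl]methanol (carbinol epimers) | COCOc1cc(OCOC)c(C(O)[C@@]2(c3ccc(OC)c(CC=C(C)C)c3OC)COC(C)(C)O2)c(OCOC)c1
F4 | step 12 | [(4R)-4-(2,4-dimethoxy-3-prenylphenyl)-2,2-dimethyl-1,3-dioxolan-4-yl][2,4,6-tris(methoxymethoxy)phenyl]methanone | COCOc1cc(OCOC)c(C(=O)[C@@]2(c3ccc(OC)c(CC=C(C)C)c3OC)COC(C)(C)O2)c(OCOC)c1
F5 | step 4 | (2R)-2-(2,4-dimethoxy-3-prenylphenyl)-2,3-dihydroxypropyl acetate | CC(=O)OC[C@@](O)(c1ccc(OC)c(CC=C(C)C)c1OC)CO
F6 | step 4 | [(4R)-4-(2,4-dimethoxy-3-prenylphenyl)-2,2-dimethyl-1,3-dioxolan-4-yl]methyl acetate | CC(=O)OC[C@@]1(c2ccc(OC)c(CC=C(C)C)c2OC)COC(C)(C)O1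
F7 | step 10 | 2-bromo-3,5-bis(methoxymethoxy)phenol | COCOc1cc(O)c(Br)c(OCOC)c1
F8 | step 10 | [2-bromo-3,5-bis(methoxymethoxy)phenoxy]trimethylsilane | COCOc1cc(O[Si](C)(C)C)c(Br)c(OCOC)c1
F9 | step 14 | (2R)-2-(2,4-dimethoxy-3-prenylphenyl)-2,3-dihydroxy-1-[2-hydroxy-4,6-bis(methoxymethoxy)phenyl]propan-1-one | COCOc1cc(O)c(C(=O)[C@](O)(CO)c2ccc(OC)c(CC=C(C)C)c2OC)c(OCOC)c1
F10 | step 14 | (3R)-3-(2,4-dimethoxy-3-prenylphenyl)-3-hydroxy-5,7-bis(methoxymethoxy)-2,3-dihydro-4H-chromen-4-one | COc1ccc([C@@]2(O)COc3cc(OCOC)cc(OCOC)c3C2=O)c(OC)c1CC=C(C)C
F11 | step 2 | 1-bromo-2,4-dimethoxybenzene | COc1ccc(Br)c(OC)c1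
A1 | alternative 1 | 1,3-dimethoxy-2-prenyl-1-(trimethylsilyloxy)buta-1,3-diene | COC(O[Si](C)(C)C)=C(CC=C(C)C)C(OC)=C
A2 | alternative 1 | 2,4-bis(methoxymethoxy)-6-[(2-oxobut-3-yn-1-yl)oxy]benzaldehyde | C#CC(=O)COc1cc(OCOC)cc(OCOC)c1C=O
A3 | alternative 1 | 2-[2-(2-hydroxy-4-methoxy-3-prenylphenyl)-2-oxoethoxy]-4,6-bis(methoxymethoxy)benzaldehyde | COc1ccc(C(=O)COc2cc(OCOC)cc(OCOC)c2C=O)c(O)c1CC=C(C)C
A4 | alternative 1 | 2-[2-(2,4-dimethoxy-3-prenylphenyl)-2-oxoethoxy]-4,6-bis(methoxymethoxy)benzaldehyde | COc1ccc(C(=O)COc2cc(OCOC)cc(OCOC)c2C=O)c(OC)c1CC=C(C)C
A5 | alternative 2 | 3-(2,4-dimethoxy-3-prenylphenyl)-5,7-bis(methoxymethoxy)-4H-chromen-4-one | COCOc1cc(OCOC)c2c(=O)c(-c3ccc(OC)c(CC=C(C)C)c3OC)coc2c1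
A6 | alternative 2 | 2,3-epoxy-2',4'-dimethoxy-5,7-bis(methoxymethoxy)-3'-prenylisoflavanone, oxirane oxygen on the face of the future C3 hydroxyl | COCOc1cc(OCOC)c2C(=O)[C@]3(c4ccc(OC)c(CC=C(C)C)c4OC)O[C@@H]3Oc2c1
A7 | alternative 3 | methyl 7-[(4R)-4-(2,4-dimethoxy-3-prenylphenyl)-2,2-dimethyl-1,3-dioxolan-4-yl]-3,5,7-trioxoheptanoate | COC(=O)CC(=O)CC(=O)CC(=O)[C@@]1(c2ccc(OC)c(CC=C(C)C)c2OC)COC(C)(C)O1
A8 | alternative 3 | [(4R)-4-(2,4-dimethoxy-3-prenylphenyl)-2,2-dimethyl-1,3-dioxolan-4-yl](2,4,6-trihydroxyphenyl)methanone | O=C(c1c(O)cc(O)cc1O)[C@@]1(c2ccc(OC)c(CC=C(C)C)c2OC)COC(C)(C)O1
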